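**Retrosynthetic overview**
1. Target ⇒ terminal alkene (pyranone carrying an undec-10-enyl chain) + AcOH: the C–O bond at the stereocentre is made last by an enantioselective Markovnikov hydroacetoxylation (key step).
2. Alkene ⇒ 3,5-diethyl-2-methoxy-6-methyl-4-pyranone + 10-bromodec-1-ene (lateral alkylation).
3. Methoxypyranone ⇒ 4-hydroxy-2-pyranone (regioselective carbonyl O-methylation, a second C–O bond).
4. Hydroxypyranone ⇒ β,δ-diketo ester (lactonisation, ring C–O bond) ⇒ methyl 2-ethyl-3-oxohexanoate + acetyl Weinreb amide ⇒ 2 × methyl butanoate.
5. Ring order: the pyranone is the only ring and is closed in step 2; the single stereocentre, (S), is set in step 5.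

Assumption: the sense of induction of the new cobalt catalyst is not known in advance, so the ligand antipode that gives the (S)-acetate is fixed by a test run on dodec-1-ene (both antipodes of the diamine are commercial).

Co-cat* (step 5) is the Co(II) complex of the salen from enantiopure 1,2-diphenylethane-1,2-diamine and 3-(2,4,6-triisopropylphenyl)-5-tert-butylsalicylaldehyde. Its 3,3′-aryl walls leave one narrow channel for the long chain.

**Route**

Step 1
Reactants: 1 methyl butanoate (2 molecules)
Product: 2 methyl 2-ethyl-3-oxohexanoate (racemic)
Conditions: NaH (0.55 equiv), MeOH (cat.), THF, reflux; then 1 M HCl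
Reagents that add atoms: none
Why: Claisen self-condensation of the ester enolate, pulled to completion by irreversible deprotonation of the β-keto ester (the routine protocol for the lower homologue from methyl propanoate); the α-stereocentre forms racemic and is erased in step 2.

Step 2
Reactants: 2 methyl 2-ethyl-3-oxohexanoate; 3 N-methoxy-N-methylacetamide
Product: 5 3,5-diethyl-4-hydroxy-6-methyl-2H-pyran-2-one, via methyl 2,4-diethyl-3,5-dioxohexanoate 4 (not isolated)
Conditions: LDA (2.2 equiv, commercial solution), THF, −78 → 0 °C; 3 (1.05 equiv), −78 → 0 °C; 1 M HCl work-up; crude, DBU (1.5 equiv), PhMe, 80 °C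
Reagents that add atoms: none
Why: γ-Acylation of the β-keto ester dianion (Huckin–Weiler dianion chemistry) with a Weinreb amide, whose chelated tetrahedral intermediate prevents over-addition and proton transfer to unreacted dianion, followed by DBU-promoted enol-lactonisation (O1–C2 bond, loss of methanol); both sp3 centres of 4 become sp2, so their configuration is irrelevant.

Step 3
Reactants: 5 3,5-diethyl-4-hydroxy-6-methyl-2H-pyran-2-one
Product: 6 3,5-diethyl-2-methoxy-6-methyl-4H-pyran-4-one
Conditions: MeOTf (1.2 equiv), CH2Cl2, 0 °C → rt; sat. aq NaHCO3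
Reagents that add atoms: methyl trifluoromethanesulfonate COS(=O)(=O)C(F)(F)F
Why: Regioselective O-methylation of a 4-hydroxy-2-pyranone with a hard, neutral methylating agent (Beak-type alkylation): the lactone carbonyl oxygen of the neutral tautomer is attacked to give a 4-hydroxy-2-methoxypyrylium triflate, which loses a proton on bicarbonate work-up to the 2-methoxy-4-pyranone, whereas basic conditions would favour the unwanted 4-methoxy-2-pyranone.

Step 4
Reactants: 6 3,5-diethyl-2-methoxy-6-methyl-4H-pyran-4-one; 7 10-bromodec-1-ene
Product: 8 3,5-diethyl-2-methoxy-6-(undec-10-en-1-yl)-4H-pyran-4-one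
Conditions: LiHMDS (1.1 equiv), THF, −78 °C; 7 (1.5 equiv), HMPA (3 equiv), −78 → −20 °C
Reagents that add atoms: none
Why: Lateral (vinylogous) deprotonation of the 6-methyl group gives the extended lithium dienolate, which is C-alkylated by the primary bromide in an SN2 reaction (the known γ-alkylation of 6-alkyl-2-methoxy-4-pyranones); the ethyl CH2 groups sit on α-carbons and are not acidified, and the terminal alkene is inert.

Step 5
Reactants: 8 3,5-diethyl-2-methoxy-6-(undec-10-en-1-yl)-4H-pyran-4-one
Product: 9 (2S)-11-(3,5-diethyl-6-methoxy-4-oxo-4H-pyran-2-yl)undecan-2-yl acetate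
Conditions: Co-cat* (5 mol %), N-fluoro-2,4,6-trimethylpyridinium triflate (1.5 equiv), PhSiH3 (1.2 equiv), AcOH (5 equiv), PhCF3, −10 °C, Ar
Reagents that add atoms: acetic acid CC(=O)O
Why: Proposed new method: enantioselective intermolecular Markovnikov hydroacetoxylation of an unactivated 1-alkene by metal-hydride hydrogen-atom transfer/radical-polar crossover – Co(III)–H (from Co(II), the N–F oxidant and PhSiH3) delivers H• to the terminal carbon, the secondary radical is captured by the chiral cobalt and oxidised to a cobalt(IV) sec-alkyl, and acetate displaces cobalt with inversion inside the confined pocket while the two diastereomeric alkylcobalt species interconvert by reversible Co–C homolysis (Curtin–Hammett), so the C–O bond-forming step sets the (S) centre by telling methyl from the long chain; the tetrasubstituted, electron-poor pyranone C=C bonds do not accept H•; closest known reaction type is the Co(salen)-catalysed Mukaiyama-type HAT hydroalkoxylation/hydroacyloxylation of alkenes, for which enantiocontrol in the intermolecular addition of a carboxylic acid to a simple 1-alkene has not been shown.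

**Compound list**
1 | methyl butanoate | CCCC(=O)OC | starting material
2 | methyl 2-ethyl-3-oxohexanoate (racemic) | CCCC(=O)C(CC)C(=O)OC | intermediate
3 | N-methoxy-N-methylacetamide | CC(=O)N(C)OC | starting material
4 | methyl 2,4-diethyl-3,5-dioxohexanoate (diastereomer/tautomer mixture, not isolated) | CCC(C(C)=O)C(=O)C(CC)C(=O)OC | intermediate
5 | 3,5-diethyl-4-hydroxy-6-methyl-2H-pyran-2-one | CCC1=C(O)C(CC)=C(C)OC1=O | intermediate
6 | 3,5-diethyl-2-methoxy-6-methyl-4H-pyran-4-one | CCc1c(C)oc(OC)c(CC)c1=O | intermediate
7 | 10-bromodec-1-ene | C=CCCCCCCCCBr | starting material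
8 | 3,5-diethyl-2-methoxy-6-(undec-10-en-1-yl)-4H-pyran-4-one | CCc1c(CCCCCCCCCC=C)oc(OC)c(CC)c1=O | intermediate
9 | (2S)-11-(3,5-diethyl-6-methoxy-4-oxo-4H-pyran-2-yl)undecan-2-yl acetate | CCc1c(CCCCCCCCC[C@H](C)OC(C)=O)oc(OC)c(CC)c1=O | target

**Totals**
Total step count: 5. Longest linear sequence: 5 (1 → 2 → 5 → 6 → 8 → 9); 3 and 7 are bought.

**Three steps most likely to fail**

Step 5 (proposed new method). The risks are low enantioselectivity (methyl versus n-alkyl), alkene isomerisation by reversible HAT, and simple reduction; ee is read by chiral HPLC against the racemate made with an achiral Co(salen). The fallback uses known chemistry, sets out from 8 and comes back at 9. Tsuji–Wacker oxidation of 8 (PdCl2 cat., CuCl, O2, DMF/H2O, rt) gives the methyl ketone 3,5-diethyl-2-methoxy-6-(10-oxoundecyl)-4H-pyran-4-one F1. A Prelog-selective alcohol dehydrogenase (for example ADH-A from Rhodococcus ruber or a screened commercial ketoreductase, NADH, propan-2-ol as hydride source, phosphate buffer pH 7 with DMSO cosolvent, 30 °C) reduces it to 3,5-diethyl-6-[(10S)-10-hydroxyundecyl]-2-methoxy-4H-pyran-4-one F2; methyl n-alkyl ketones routinely give the (S)-alcohol in >99% ee. Acetylation (Ac2O, pyridine, DMAP cat., CH2Cl2) then gives 9 with retention. This costs two more steps.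

Step 4 (lateral alkylation with an unactivated bromide). The risks are sluggish alkylation and self-condensation of the dienolate at the 2-methoxy position. The fallback sets out from 2 and comes back at 8, with the chain built in before ring closure. The dianion of 2 (LDA, 2.2 equiv of 2 per ester) is acylated with methyl dodec-11-enoate (THF, −78 → 0 °C) to methyl 2,4-diethyl-3,5-dioxohexadec-15-enoate F3. DBU in toluene at 80 °C closes it to 3,5-diethyl-4-hydroxy-6-(undec-10-en-1-yl)-2H-pyran-2-one F4, and MeOTf in CH2Cl2, as in step 3, gives 8. This is one operation shorter than the main line, but it depends on a speciality ester sold in small lots, whereas the main line uses only bulk chemicals.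

Step 3 (regioselectivity of the O-methylation). The risk is formation of the isomeric 4-methoxy-2-pyranone. The fallback sets out from 4 and comes back at 6; the ring is closed with the ester methoxy group kept, so no methylation is needed. DBU is omitted in step 2, 4 is isolated and treated with Ph3P/CCl4 in THF at rt (Appel-type cyclodehydration: the enolised 1,3-diketone is activated at oxygen, the ester carbonyl oxygen closes the ring and a proton is lost), which gives 6 directly. This way makes no new compound (F0).

**Further compounds**
F1 | step 5 | 3,5-diethyl-2-methoxy-6-(10-oxoundecyl)-4H-pyran-4-one | CCc1c(CCCCCCCCCC(C)=O)oc(OC)c(CC)c1=O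
F2 | step 5 | 3,5-diethyl-6-[(10S)-10-hydroxyundecyl]-2-methoxy-4H-pyran-4-one | CCc1c(CCCCCCCCC[C@H](C)O)oc(OC)c(CC)c1=O
F3 | step 4 | methyl 2,4-diethyl-3,5-dioxohexadec-15-enoate | COC(=O)C(CC)C(=O)C(CC)C(=O)CCCCCCCCCC=C
F4 | step 4 | 3,5-diethyl-4-hydroxy-6-(undec-10-en-1-yl)-2H-pyran-2-one | CCC1=C(O)C(CC)=C(CCCCCCCCCC=C)OC1=O
F0 | step 3 | none | none
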